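J is the product to watch, and in both vessels it comes from D, so I counted lifetimes of the Q that feeds D.

    Z → G (k1 = 2.51 × 10⁻⁴ s⁻¹)
    G → Q (k2 = 1.29 × 10⁻⁴ s⁻¹)
    Q ⇌ D (K3 = 3.0, k3 = 3.15 × 10⁻⁵ s⁻¹)
    D → J (k4 = 5.65 × 10⁻⁵ s⁻¹)
    D → L (k5 = 1.60 × 10⁻⁴ s⁻¹)

| setting | Thursday's | Monday's |
|---|---|---|
| Z | 0.20 M | 0.20 M |
| remark | a single well-mixed tank run continuously and read at steady state, 30 h in it on average | everything together in a closed stirred flask, run for 30 h |
| time |  | 30 h |

1. the set-up with the highest amount of J at the outlet or at the end, in percent of the Z put in ("none" if the first two lie within 2 percentage points) (Thursday's / Monday's / none)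
2. amount of J at the outlet or at the end, in percent of the Z put in, Thursday's
3. amount of J at the outlet or at the end, in percent of the Z put in, Monday's

I drew c_J for Monday's flask first. The slope at the start is zero, since the mixture holds Z and c_D is zero. The knee comes after the lifetimes of Z and G, which add up to 3.26 h. The forward step from Q to D is the rate-limiting step, with a forward lifetime of 8.82 h. Part of D returns to Q, so I corrected the forward lifetime for that return:

life = 9.25 h

This net lifetime of Q, longer than the forward lifetime, is the time constant with which Q leaks away for good.

Of what leaves D for good, the selectivity toward J is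

share = 26.1%

This is the level c_J runs into. Past the knee, c_J climbs at 0.0282 h⁻¹ of the charge, and the slope decays with the net lifetime. D rides on Q at a ratio of 0.139. By my reckoning c_J crosses the falling c_Q at 18.1 h. At the end of Monday's run:

lifetimes counted = 2.89
Q remaining = 5.55%
J = 24.4%

Thursday's tank takes each stage as a ratio instead of an exponential:

reaching Q = 90.0%
Q at the outlet = 21.2%
J = 17.2%

By my reckoning, Thursday's outlet carries more Q than Monday's flask holds at its end, so I expected Monday's to win.

The forecast gave Monday's, with 17.2% for Thursday's tank and 24.3% for Monday's flask, saying of Monday's flask that “Only the slow mode survives”.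

The simulation gave Monday's, with 17.2% for Thursday's tank and 24.3% for Monday's flask.

In Monday's flask, Q stood at 5.84% after 30.0 h, against the 5.55% reckoned from the net lifetime. The neighbouring flask is the same charge read at 12 h. There the count is 0.945 lifetimes, which leaves 38.9% as Q and gives 14.5% as J. That flask held Q at 39.4%, L at 39.7% and J at 14.0%.

(The constants used here were set for the occasion; what happens was integrated by code.)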